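The 28-membered lactone is opened at two sp2–sp2 bonds, C19–C20 and C21–C22, flanking the central C20=C21 alkene of the all-E C16–C25 pentaene. That feature, a vinylene between two equal E,E-diene arms (C16–C19 and C22–C25) inside the ring, lets (E)-1,2-bis(tributylstannyl)ethene stitch two dienyl iodide termini, so one palladium-catalysed operation forms both bonds, completes the pentaene and closes the only ring. The precursor is an open-chain ester (C1 acid, C27 alcohol) ending in E,E-dienyl iodides at C19 and C22, with TBS ethers at C3, C11, C13 and C15 and free hydroxyls at C5 and C9, assembled from three fragments by aldol and esterification.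

Key step: step 22

Remark: atoms are numbered from the lactone carbonyl C1 along the polyol and the pentaene to C27, the carbon bearing the ring oxygen; glutaraldehyde is assumed to be used as the anhydrous monomer, distilled from the commercial aqueous solution just before use.

Step 1
Reactants: 1 glutaraldehyde
Product: 2 (4S,8S)-undeca-1,10-diene-4,8-diol
Conditions: (+)-Ipc2B(allyl) (from (−)-α-pinene, 1 M in pentane, 2.4 equiv), Et2O, −78 °C; then 3 M NaOH, 30% H2O2, 0 °C to rt
Reagents that add atoms: (+)-B-allyldiisopinocampheylborane, C=CCB([C@H]1C[C@H]2C[C@@H]([C@@H]1C)C2(C)C)[C@H]1C[C@H]2C[C@@H]([C@@H]1C)C2(C)C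
Why: Two-directional Brown allylboration through chair Zimmerman–Traxler transition states, in which the isopinocampheyl groups of this reagent antipode direct allyl transfer to the face giving (S) carbinols from unbranched alkanals, so C5 and C9 are set together by the reagent and most minor-face error ends in the meso diol, removable here or as a diastereomer after step 4.

Step 2
Reactants: 2 (4S,8S)-undeca-1,10-diene-4,8-diol
Product: 3 (4S,8S)-4,8-bis(4-methoxybenzyloxy)undeca-1,10-diene
Conditions: NaH, PMBCl, Bu4NI (cat.), DMF, 0 °C to rt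
Reagents that add atoms: 4-methoxybenzyl chloride, COc1ccc(CCl)cc1
Why: Williamson etherification of both secondary alkoxides; the C9 PMB ether is the β-alkoxy group needed later for 1,5-induction and both ethers can be removed oxidatively before any long polyene exists.

Step 3
Reactants: 3 (4S,8S)-4,8-bis(4-methoxybenzyloxy)undeca-1,10-diene
Product: 5 (3S,7S)-3,7-bis(4-methoxybenzyloxy)dec-9-enal, via terminal diol 4 (not isolated)
Conditions: OsO4 (2 mol%), NaIO4 (2.0 equiv), 2,6-lutidine, dioxane/H2O (3:1), rt, stopped near half conversion; recovered 3 recycled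
Reagents that add atoms: OsO4, O=[Os](=O)(=O)=O, re-formed by NaIO4, [Na+].[O-]I(=O)(=O)=O, the terminal source of the aldehyde oxygen
Why: Lemieux–Johnson oxidation (catalytic dihydroxylation, then periodate glycol cleavage) run with periodate limiting; the two vinyl groups of C2-symmetric 3 are homotopic, so only one mono-aldehyde can form, and unreacted diene and over-cleaved dialdehyde should separate by polarity.

Step 4
Reactants: 5 (3S,7S)-3,7-bis(4-methoxybenzyloxy)dec-9-enal; 6 (S)-4-benzyl-3-propionyloxazolidin-2-one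
Product: 8 (S)-4-benzyl-3-[(2S,3R,5S,9S)-3-hydroxy-5,9-bis(4-methoxybenzyloxy)-2-methyldodec-11-enoyl]oxazolidin-2-one, via dibutylboron enolate 7 (not isolated)
Conditions: 6, Bu2BOTf, i-Pr2NEt, CH2Cl2, −78 to 0 °C; 5, −78 to 0 °C; pH 7 buffer, MeOH, 30% H2O2, 0 °C
Reagents that add atoms: none
Why: Evans syn aldol, in which Z-enolate 7 reacts through a chair Zimmerman–Traxler transition state with the auxiliary carbonyl dipole opposed to the enolate oxygen, so the benzyl group shields one enolate face and C2 (S) and C3 (R) are set under reagent control irrespective of the C5 ether.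

Step 5
Reactants: 8 C1–C11 aldol adduct
Product: 9 C3 tert-butyldimethylsilyl ether of 8 ((2S,3R,5S,9S) acyl chain, terminal alkene retained)
Conditions: TBSOTf, 2,6-lutidine, CH2Cl2, −78 to 0 °C
Reagents that add atoms: tert-butyldimethylsilyl triflate, CC(C)(C)[Si](C)(C)OS(=O)(=O)C(F)(F)F
Why: Silyl triflate silylation of the hindered secondary alcohol, which blocks retro-aldol and keeps the C3 hydroxyl out of the later boron and acylation chemistry.

Step 6
Reactants: 9 C3 TBS ether of the C1–C11 alkene
Product: 10 (S)-4-benzyl-3-[(2S,3R,5S,9S)-3-(tert-butyldimethylsilyloxy)-5,9-bis(4-methoxybenzyloxy)-2-methyl-11-oxododecanoyl]oxazolidin-2-one (C11 ketone, C12 methyl)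
Conditions: PdCl2 (10 mol%), Cu(OAc)2 (20 mol%), O2 (1 atm), DMA/H2O (7:1), rt
Reagents that add atoms: water, O
Why: Tsuji–Wacker oxidation, in which Markovnikov hydroxypalladation of the terminal alkene and β-hydride elimination give the methyl ketone, while the acid-free copper acetate variant should leave the PMB, silyl and imide groups intact.

Step 7
Reactants: 6 (S)-4-benzyl-3-propionyloxazolidin-2-one; 11 (E)-4,4-dimethoxybut-2-enal
Product: 13 (S)-4-benzyl-3-[(2S,3R,4E)-3-hydroxy-6,6-dimethoxy-2-methylhex-4-enoyl]oxazolidin-2-one, via diethylboron enolate 12 (not isolated)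
Conditions: 6, Et2BOTf (freshly distilled), i-Pr2NEt, CH2Cl2, −78 to 0 °C; 11, −78 to 0 °C; pH 7 buffer, MeOH, 30% H2O2, 0 °C
Reagents that add atoms: none
Why: Evans syn aldol through the Z-diethylboron enolate 12, which reacts through the same chair Zimmerman–Traxler transition state as the dibutylboron enolate of step 4 so that the (S)-auxiliary sets C14 and C15, adds 1,2 to the enal, and leaves only volatile ethanol from the boron ligands after the buffered oxidative work-up, which the acetal of this polar adduct should survive.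

Step 8
Reactants: 13 C13–C18 aldol adduct
Product: 14 (S)-4-benzyl-3-[(2S,3R,4E)-3-(tert-butyldimethylsilyloxy)-6,6-dimethoxy-2-methylhex-4-enoyl]oxazolidin-2-one
Conditions: TBSOTf, 2,6-lutidine, CH2Cl2, −78 °C
Reagents that add atoms: tert-butyldimethylsilyl triflate, CC(C)(C)[Si](C)(C)OS(=O)(=O)C(F)(F)F
Why: Low-temperature silyl triflate silylation of the allylic alcohol; any premature unmasking of the allylic acetal is harmless because the next step removes it.

Step 9
Reactants: 14 TBS ether acetal
Product: 15 (S)-4-benzyl-3-[(2S,3R,4E)-3-(tert-butyldimethylsilyloxy)-2-methyl-6-oxohex-4-enoyl]oxazolidin-2-one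
Conditions: PPTS (cat.), acetone/H2O (10:1), rt
Reagents that add atoms: water, O
Why: Acid-catalysed acetal hydrolysis, in which the allylic dimethyl acetal ionises easily to a conjugated oxocarbenium ion and so hydrolyses under conditions that should spare the secondary TBS ether and the imide, with the E geometry retained.

Step 10
Reactants: 15 C13–C18 enal
Product: 16 (S)-4-benzyl-3-[(2S,3R,4E,6E)-3-(tert-butyldimethylsilyloxy)-7-iodo-2-methylhepta-4,6-dienoyl]oxazolidin-2-one
Conditions: CrCl2 (8 equiv), CHI3 (2.5 equiv), THF/1,4-dioxane (1:6), 0 °C to rt, dark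
Reagents that add atoms: iodoform, IC(I)I
Why: Takai iodo-olefination, in which the gem-dichromium species from CHI3 and divalent chromium adds only to the aldehyde (the imide is inert) and elimination from the less hindered β-oxido chromium intermediate should favour the E alkene, giving the E,E-dienyl iodide C16–C19.

Step 11
Reactants: 16 dienyl iodide imide
Product: 17 (2R,3R,4E,6E)-3-(tert-butyldimethylsilyloxy)-7-iodo-2-methylhepta-4,6-dien-1-ol
Conditions: LiBH4, MeOH (1 equiv), THF, 0 °C
Reagents that add atoms: none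
Why: Reductive cleavage of the N-acyloxazolidinone by hydride attack at the exocyclic carbonyl; the alkenyl iodide and silyl ether are inert and the auxiliary is recovered.

Step 12
Reactants: 17 C13–C19 primary alcohol
Product: 18 (2S,3R,4E,6E)-3-(tert-butyldimethylsilyloxy)-7-iodo-2-methylhepta-4,6-dienal
Conditions: Dess–Martin periodinane, CH2Cl2, 0 °C to rt; used at once
Reagents that add atoms: none
Why: Dess–Martin oxidation under non-basic conditions, chosen because the C14 stereocentre α to the new aldehyde epimerises easily.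

Step 13
Reactants: 10 C1–C12 methyl ketone; 18 C13–C19 aldehyde
Product: 20 C1–C19 β-hydroxy ketone (imide of 10 extended at C12 by the C13–C19 unit; 2S,3R,5S,9S,13R,14R,15R,16E,18E; 13-OH free), via boron enolate 19 (not isolated)
Conditions: 10, Bu2BOTf, i-Pr2NEt, Et2O, −78 °C; 18 (1.3 equiv), −78 °C; pH 7 buffer, MeOH, 30% H2O2, 0 °C
Reagents that add atoms: none
Why: Boron-mediated 1,5-anti aldol of a β-alkoxy methyl ketone, in which kinetic enolisation occurs at the methyl group (the C2 hydrogen of the α-branched imide is shielded by allylic strain) to give enolate 19, whose boat-like transition state places the C9 PMB ether so that C13 forms anti to C9, an enolate-based induction that should override the modest Felkin preference of the α-methyl aldehyde.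

Step 14
Reactants: 20 C1–C19 β-hydroxy ketone
Product: 21 C1–C19 11,13-anti diol (2S,3R,5S,9S,11R,13R,14R,15R; C11 spatially as in the target)
Conditions: Me4NBH(OAc)3, MeCN/AcOH (1:1), −30 to −20 °C
Reagents that add atoms: none
Why: Evans–Saksena reduction, in which ligand exchange binds the C13 hydroxyl to boron and hydride is delivered intramolecularly through a chair transition state to give the 11,13-anti diol and so the C11 centre; the C9 PMB ether cannot direct.

Step 15
Reactants: 21 C1–C19 anti diol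
Product: 22 C1–C19 imide with TBS ethers at C3, C11, C13 and C15 and PMB ethers at C5 and C9 (2S,3R,5S,9S,11S,13R,14R,15R)
Conditions: TBSOTf (3 equiv), 2,6-lutidine, CH2Cl2, −78 to 0 °C
Reagents that add atoms: tert-butyldimethylsilyl triflate, CC(C)(C)[Si](C)(C)OS(=O)(=O)C(F)(F)F
Why: Silyl triflate bis-silylation of the 1,3-diol, after which no free hydroxyl remains to interfere with acid activation.

Step 16
Reactants: 22 fully protected C1–C19 imide
Product: 23 C1–C19 seco acid (2S,3R,5S,9S,11S,13R,14R,15R,16E,18E)-3,11,13,15-tetrakis(tert-butyldimethylsilyloxy)-19-iodo-5,9-bis(4-methoxybenzyloxy)-2,14-dimethylnonadeca-16,18-dienoic acid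
Conditions: LiOH, 30% H2O2, THF/H2O (3:1), 0 °C; Na2SO3; 1 M HCl to pH 3
Reagents that add atoms: hydrogen peroxide (acting as LiOOH), OO
Why: Hydroperoxide cleavage of the N-acyloxazolidinone, where the α-effect nucleophile attacks the exocyclic carbonyl even in this hindered imide without epimerising C2; the PMB ethers are kept at this stage because a free C5 hydroxyl δ to the activated imide would lactonise with loss of the auxiliary.

Step 17
Reactants: 24 acetaldehyde
Product: 25 (2R,3R)-3-methylpent-4-en-2-ol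
Conditions: cis-2-butene, n-BuLi, KOt-Bu, THF, −78 to −45 °C; (−)-Ipc2BOMe (from (+)-α-pinene), −78 °C; BF3·OEt2; 24, −78 °C; 3 M NaOH, 30% H2O2; fractional distillation
Reagents that add atoms: cis-2-butene, C/C=C\C, delivered as (−)-B-[(Z)-but-2-enyl]diisopinocampheylborane, C/C=C\CB([C@@H]1C[C@@H]2C[C@H]([C@H]1C)C2(C)C)[C@@H]1C[C@@H]2C[C@H]([C@H]1C)C2(C)C
Why: Brown (Z)-crotylboration through a chair Zimmerman–Traxler transition state, in which the Z crotyl geometry gives the 26,27-syn relationship and this isopinocampheyl antipode selects the aldehyde face that leads to the (2R,3R) alcohol.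

Step 18
Reactants: 25 (2R,3R)-3-methylpent-4-en-2-ol; 26 (E)-but-2-enal
Product: 27 (2E,4R,5R)-5-hydroxy-4-methylhex-2-enal
Conditions: 26 (5 equiv), second-generation Hoveyda–Grubbs catalyst (5 mol%), CH2Cl2, 40 °C
Reagents that add atoms: none
Why: Olefin cross-metathesis of a terminal alkene with an electron-poor partner used in excess, where the allylically branched alkene homodimerises slowly, the enal should form as the thermodynamically preferred E isomer, and the free alcohol and both stereocentres are untouched.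

Step 19
Reactants: 27 (2E,4R,5R)-5-hydroxy-4-methylhex-2-enal
Product: 28 (2R,3R,4E,6E)-7-iodo-3-methylhepta-4,6-dien-2-ol
Conditions: CrCl2 (10 equiv), CHI3 (2.5 equiv), THF/1,4-dioxane (1:6), 0 °C to rt, dark
Reagents that add atoms: iodoform, IC(I)I
Why: Takai iodo-olefination as in step 10, with extra CrCl2 to allow for the free hydroxyl (held as a chromium alkoxide), which should give the E,E-dienyl iodide C22–C25.

Step 20
Reactants: 23 C1–C19 seco acid; 28 (2R,3R,4E,6E)-7-iodo-3-methylhepta-4,6-dien-2-ol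
Product: 30 bis-PMB seco ester bearing two E,E-dienyl iodides (C1 ester of the C27 oxygen), via mixed anhydride 29 (not isolated)
Conditions: 23, 2,4,6-trichlorobenzoyl chloride, Et3N, toluene, rt; then 28 (1.3 equiv), DMAP, toluene, rt
Reagents that add atoms: none
Why: Yamaguchi esterification, in which DMAP attacks mixed anhydride 29 at the less hindered aliphatic carbonyl and the acylpyridinium acylates the hindered C27 alcohol with retention at C27 and, under these mild conditions, without epimerisation at C2.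

Step 21
Reactants: 30 bis-PMB seco ester
Product: 31 seco ester with free C5 and C9 hydroxyls, TBS ethers at C3, C11, C13 and C15 and E,E-dienyl iodides at C19 and C22
Conditions: DDQ (3 equiv), CH2Cl2/pH 7 phosphate buffer (10:1), 0 °C, dark
Reagents that add atoms: none
Why: Oxidative PMB ether cleavage by DDQ (charge-transfer hydride abstraction, then hydrolysis of the oxocarbenium ions), placed here because C1 is now a hindered secondary ester that a free C5 hydroxyl should not attack under neutral buffered conditions, and because nothing longer than a diene is yet present.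

Step 22
Reactants: 31 diol seco ester with two dienyl iodides; 32 (E)-1,2-bis(tributylstannyl)ethene
Product: 34 tetra-TBS pentaene macrolactone (28-membered ring; the 3,11,13,15-tetrakis-O-TBS ether of the target), via trienylstannane 33 (not isolated)
Conditions: PdCl2(MeCN)2 (20 mol%), i-Pr2NEt, degassed DMF/THF (1:1), 1 mM in 31, 32 (1.05 equiv) added over 10 h by syringe pump, rt, dark
Reagents that add atoms: none
Why: Double Stille coupling: zerovalent palladium, formed in situ from the precatalyst, inserts into one dienyl C–I bond, transmetallation with one tin of 32 and reductive elimination give trienylstannane 33, and a second oxidative addition at the remaining dienyl iodide, intramolecular transmetallation and reductive elimination form the other bond. The closest known reaction type is the stitching macrocyclization of an open-chain bis(alkenyl iodide) with this same distannane to a macrocyclic triene, applied here to two dienyl iodides. The 28-membered lactone ring is closed end to end by the second, intramolecular sp2–sp2 coupling (C19–C20 or C21–C22, whichever terminus reacts last) at the centre of the C16–C25 pentaene. No stereocentre is created; the all-E geometry follows from the E,E-iodides, the E-distannane and retention of configuration in transmetallation and reductive elimination. The step needs ring closure to outrun oligomerization and double stannylation, which the 1 mM concentration, one equivalent of slowly added 32 and the chemical equivalence of the two termini (either coupling order converges on 34) should secure. Neutral, dark, oxygen-free conditions protect the new pentaene, and free hydroxyls, silyl ethers and the ester are spectators in Stille coupling.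

Step 23
Reactants: 34 tetra-TBS pentaene macrolactone
Product: 35 CNP0245606.1, (2S,3R,5S,9S,11S,13R,14R,15R,16E,18E,20E,22E,24E,26R,27R)-3,5,9,11,13,15-hexahydroxy-2,14,26-trimethyloctacosa-16,18,20,22,24-pentaen-27-olide
Conditions: HF·pyridine, excess pyridine, THF, 0 °C to rt, plastic vessel, dark; NaHCO3 quench
Reagents that add atoms: none
Why: Fluoride-mediated desilylation with pyridine-buffered HF·pyridine, where only four silyl ethers remain, the medium should be too weakly acidic to ionise the allylic C15 position or open the lactone, and no base is present to trigger acyl migration or elimination.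

Compound list
1 | glutaraldehyde (pentanedial; C5–C9) | O=CCCCC=O | starting material
2 | (4S,8S)-undeca-1,10-diene-4,8-diol | C=CC[C@@H](O)CCC[C@H](O)CC=C | intermediate
3 | (4S,8S)-4,8-bis(4-methoxybenzyloxy)undeca-1,10-diene | C=CC[C@@H](OCc1ccc(OC)cc1)CCC[C@H](OCc1ccc(OC)cc1)CC=C | intermediate
4 | (4S,8S)-4,8-bis(4-methoxybenzyloxy)undec-10-ene-1,2-diol (both C2 epimers; not isolated) | OCC(O)C[C@@H](OCc1ccc(OC)cc1)CCC[C@H](OCc1ccc(OC)cc1)CC=C | intermediate
5 | (3S,7S)-3,7-bis(4-methoxybenzyloxy)dec-9-enal (C3–C11; the alkene carbons become C11 and C12) | O=CC[C@@H](OCc1ccc(OC)cc1)CCC[C@H](OCc1ccc(OC)cc1)CC=C | intermediate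
6 | (S)-4-benzyl-3-propionyloxazolidin-2-one | CCC(=O)N1[C@@H](Cc2ccccc2)COC1=O | starting material
7 | Z-dibutylboron enolate of 6 (not isolated) | C/C=C(\OB(CCCC)CCCC)N1[C@@H](Cc2ccccc2)COC1=O | intermediate
8 | (S)-4-benzyl-3-[(2S,3R,5S,9S)-3-hydroxy-5,9-bis(4-methoxybenzyloxy)-2-methyldodec-11-enoyl]oxazolidin-2-one | O=C1OC[C@H](Cc2ccccc2)N1C(=O)[C@@H](C)[C@H](O)C[C@@H](OCc1ccc(OC)cc1)CCC[C@H](OCc1ccc(OC)cc1)CC=C | intermediate
9 | (S)-4-benzyl-3-[(2S,3R,5S,9S)-3-(tert-butyldimethylsilyloxy)-5,9-bis(4-methoxybenzyloxy)-2-methyldodec-11-enoyl]oxazolidin-2-one | O=C1OC[C@H](Cc2ccccc2)N1C(=O)[C@@H](C)[C@H](O[Si](C)(C)C(C)(C)C)C[C@@H](OCc1ccc(OC)cc1)CCC[C@H](OCc1ccc(OC)cc1)CC=C | intermediate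
10 | (S)-4-benzyl-3-[(2S,3R,5S,9S)-3-(tert-butyldimethylsilyloxy)-5,9-bis(4-methoxybenzyloxy)-2-methyl-11-oxododecanoyl]oxazolidin-2-one (C1–C12 methyl ketone) | O=C1OC[C@H](Cc2ccccc2)N1C(=O)[C@@H](C)[C@H](O[Si](C)(C)C(C)(C)C)C[C@@H](OCc1ccc(OC)cc1)CCC[C@H](OCc1ccc(OC)cc1)CC(C)=O | intermediate
11 | (E)-4,4-dimethoxybut-2-enal (fumaraldehyde mono(dimethyl acetal); C15–C18) | COC(OC)/C=C/C=O | starting material
12 | Z-diethylboron enolate of 6 (not isolated) | C/C=C(\OB(CC)CC)N1[C@@H](Cc2ccccc2)COC1=O | intermediate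
13 | (S)-4-benzyl-3-[(2S,3R,4E)-3-hydroxy-6,6-dimethoxy-2-methylhex-4-enoyl]oxazolidin-2-one | O=C1OC[C@H](Cc2ccccc2)N1C(=O)[C@@H](C)[C@H](O)/C=C/C(OC)OC | intermediate
14 | (S)-4-benzyl-3-[(2S,3R,4E)-3-(tert-butyldimethylsilyloxy)-6,6-dimethoxy-2-methylhex-4-enoyl]oxazolidin-2-one | O=C1OC[C@H](Cc2ccccc2)N1C(=O)[C@@H](C)[C@H](O[Si](C)(C)C(C)(C)C)/C=C/C(OC)OC | intermediate
15 | (S)-4-benzyl-3-[(2S,3R,4E)-3-(tert-butyldimethylsilyloxy)-2-methyl-6-oxohex-4-enoyl]oxazolidin-2-one | O=C1OC[C@H](Cc2ccccc2)N1C(=O)[C@@H](C)[C@H](O[Si](C)(C)C(C)(C)C)/C=C/C=O | intermediate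
16 | (S)-4-benzyl-3-[(2S,3R,4E,6E)-3-(tert-butyldimethylsilyloxy)-7-iodo-2-methylhepta-4,6-dienoyl]oxazolidin-2-one | O=C1OC[C@H](Cc2ccccc2)N1C(=O)[C@@H](C)[C@H](O[Si](C)(C)C(C)(C)C)/C=C/C=C/I | intermediate
17 | (2R,3R,4E,6E)-3-(tert-butyldimethylsilyloxy)-7-iodo-2-methylhepta-4,6-dien-1-ol | OC[C@@H](C)[C@H](O[Si](C)(C)C(C)(C)C)/C=C/C=C/I | intermediate
18 | (2S,3R,4E,6E)-3-(tert-butyldimethylsilyloxy)-7-iodo-2-methylhepta-4,6-dienal (C13–C19) | O=C[C@@H](C)[C@H](O[Si](C)(C)C(C)(C)C)/C=C/C=C/I | intermediate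
19 | dibutylboron enolate of methyl ketone 10 (C11 enol borinate, C12 methylene; not isolated) | O=C1OC[C@H](Cc2ccccc2)N1C(=O)[C@@H](C)[C@H](O[Si](C)(C)C(C)(C)C)C[C@@H](OCc1ccc(OC)cc1)CCC[C@H](OCc1ccc(OC)cc1)CC(=C)OB(CCCC)CCCC | intermediate
20 | C1–C19 β-hydroxy ketone: (S)-4-benzyloxazolidin-2-one imide of the (2S,3R,5S,9S,13R,14R,15R,16E,18E)-3,15-bis(tert-butyldimethylsilyloxy)-13-hydroxy-19-iodo-5,9-bis(4-methoxybenzyloxy)-2,14-dimethyl-11-oxononadeca-16,18-dienoyl chain | O=C1OC[C@H](Cc2ccccc2)N1C(=O)[C@@H](C)[C@H](O[Si](C)(C)C(C)(C)C)C[C@@H](OCc1ccc(OC)cc1)CCC[C@H](OCc1ccc(OC)cc1)CC(=O)C[C@@H](O)[C@@H](C)[C@H](O[Si](C)(C)C(C)(C)C)/C=C/C=C/I | intermediate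
21 | C1–C19 11,13-anti diol: imide of the (2S,3R,5S,9S,11R,13R,14R,15R,16E,18E)-3,15-bis(tert-butyldimethylsilyloxy)-11,13-dihydroxy-19-iodo-5,9-bis(4-methoxybenzyloxy)-2,14-dimethylnonadeca-16,18-dienoyl chain | O=C1OC[C@H](Cc2ccccc2)N1C(=O)[C@@H](C)[C@H](O[Si](C)(C)C(C)(C)C)C[C@@H](OCc1ccc(OC)cc1)CCC[C@H](OCc1ccc(OC)cc1)C[C@H](O)C[C@@H](O)[C@@H](C)[C@H](O[Si](C)(C)C(C)(C)C)/C=C/C=C/I | intermediate
22 | C1–C19 imide with TBS ethers at C3, C11, C13, C15 and PMB ethers at C5, C9 (2S,3R,5S,9S,11S,13R,14R,15R,16E,18E) | O=C1OC[C@H](Cc2ccccc2)N1C(=O)[C@@H](C)[C@H](O[Si](C)(C)C(C)(C)C)C[C@@H](OCc1ccc(OC)cc1)CCC[C@H](OCc1ccc(OC)cc1)C[C@H](O[Si](C)(C)C(C)(C)C)C[C@@H](O[Si](C)(C)C(C)(C)C)[C@@H](C)[C@H](O[Si](C)(C)C(C)(C)C)/C=C/C=C/I | intermediate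
23 | (2S,3R,5S,9S,11S,13R,14R,15R,16E,18E)-3,11,13,15-tetrakis(tert-butyldimethylsilyloxy)-19-iodo-5,9-bis(4-methoxybenzyloxy)-2,14-dimethylnonadeca-16,18-dienoic acid (C1–C19 seco acid) | OC(=O)[C@@H](C)[C@H](O[Si](C)(C)C(C)(C)C)C[C@@H](OCc1ccc(OC)cc1)CCC[C@H](OCc1ccc(OC)cc1)C[C@H](O[Si](C)(C)C(C)(C)C)C[C@@H](O[Si](C)(C)C(C)(C)C)[C@@H](C)[C@H](O[Si](C)(C)C(C)(C)C)/C=C/C=C/I | intermediate
24 | acetaldehyde (C27 and its methyl) | CC=O | starting material
25 | (2R,3R)-3-methylpent-4-en-2-ol | C=C[C@@H](C)[C@@H](C)O | intermediate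
26 | (E)-but-2-enal (crotonaldehyde; supplies C23 and C24) | C/C=C/C=O | starting material
27 | (2E,4R,5R)-5-hydroxy-4-methylhex-2-enal | O=C/C=C/[C@@H](C)[C@@H](C)O | intermediate
28 | (2R,3R,4E,6E)-7-iodo-3-methylhepta-4,6-dien-2-ol (C22–C27) | I/C=C/C=C/[C@@H](C)[C@@H](C)O | intermediate
29 | mixed anhydride of acid 23 with 2,4,6-trichlorobenzoic acid (not isolated) | Clc1cc(Cl)cc(Cl)c1C(=O)OC(=O)[C@@H](C)[C@H](O[Si](C)(C)C(C)(C)C)C[C@@H](OCc1ccc(OC)cc1)CCC[C@H](OCc1ccc(OC)cc1)C[C@H](O[Si](C)(C)C(C)(C)C)C[C@@H](O[Si](C)(C)C(C)(C)C)[C@@H](C)[C@H](O[Si](C)(C)C(C)(C)C)/C=C/C=C/I | intermediate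
30 | (2R,3R,4E,6E)-7-iodo-3-methylhepta-4,6-dien-2-yl ester of acid 23 (bis-PMB seco ester with two E,E-dienyl iodides) | I/C=C/C=C/[C@@H](C)[C@@H](C)OC(=O)[C@@H](C)[C@H](O[Si](C)(C)C(C)(C)C)C[C@@H](OCc1ccc(OC)cc1)CCC[C@H](OCc1ccc(OC)cc1)C[C@H](O[Si](C)(C)C(C)(C)C)C[C@@H](O[Si](C)(C)C(C)(C)C)[C@@H](C)[C@H](O[Si](C)(C)C(C)(C)C)/C=C/C=C/I | intermediate
31 | 5,9-diol seco ester (30 without the PMB groups; TBS at C3, C11, C13, C15; dienyl iodides at C19 and C22; 2S,3R,5S,9S,11S,13R,14R,15R,26R,27R) | I/C=C/C=C/[C@@H](C)[C@@H](C)OC(=O)[C@@H](C)[C@H](O[Si](C)(C)C(C)(C)C)C[C@@H](O)CCC[C@H](O)C[C@H](O[Si](C)(C)C(C)(C)C)C[C@@H](O[Si](C)(C)C(C)(C)C)[C@@H](C)[C@H](O[Si](C)(C)C(C)(C)C)/C=C/C=C/I | intermediate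
32 | (E)-1,2-bis(tributylstannyl)ethene (C20 and C21) | CCCC[Sn](CCCC)(CCCC)/C=C/[Sn](CCCC)(CCCC)CCCC | starting material
33 | mono-coupled intermediate: 31 with the C19 iodide replaced by an (E)-2-(tributylstannyl)vinyl group (C16–C21 trienylstannane; C22 iodide intact; not isolated) | I/C=C/C=C/[C@@H](C)[C@@H](C)OC(=O)[C@@H](C)[C@H](O[Si](C)(C)C(C)(C)C)C[C@@H](O)CCC[C@H](O)C[C@H](O[Si](C)(C)C(C)(C)C)C[C@@H](O[Si](C)(C)C(C)(C)C)[C@@H](C)[C@H](O[Si](C)(C)C(C)(C)C)/C=C/C=C/C=C/[Sn](CCCC)(CCCC)CCCC | intermediate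
34 | 3,11,13,15-tetrakis-O-(tert-butyldimethylsilyl) ether of the target (28-membered all-E pentaene macrolactone) | C[C@H]1[C@H](O[Si](C)(C)C(C)(C)C)/C=C/C=C/C=C/C=C/C=C/[C@@H](C)[C@@H](C)OC(=O)[C@@H](C)[C@H](O[Si](C)(C)C(C)(C)C)C[C@@H](O)CCC[C@H](O)C[C@H](O[Si](C)(C)C(C)(C)C)C[C@H]1O[Si](C)(C)C(C)(C)C | intermediate
35 | CNP0245606.1, (2S,3R,5S,9S,11S,13R,14R,15R,16E,18E,20E,22E,24E,26R,27R)-3,5,9,11,13,15-hexahydroxy-2,14,26-trimethyloctacosa-16,18,20,22,24-pentaen-27-olide | C[C@H]1[C@H](O)/C=C/C=C/C=C/C=C/C=C/[C@@H](C)[C@@H](C)OC(=O)[C@@H](C)[C@H](O)C[C@@H](O)CCC[C@H](O)C[C@H](O)C[C@H]1O | target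

Total step count: 23. Longest linear sequence: 14 steps (steps 1–6, 13–16 and 20–23 from glutaraldehyde; the branch through steps 7–12 is equally long).

Steps most likely to fail

Step 22. What may go wrong: intermolecular coupling of the mono-coupled stannane (oligomerization), stannylation of both termini before ring closure, or isomerization of the growing polyene. Fallback: ring closure by a one-bond intramolecular Suzuki–Miyaura coupling, with the 1:1 stoichiometry built into the substrate. It sets out from iodide 28. Hydrostannation of commercial ethynylboronic acid MIDA ester (Bu3SnH, PdCl2(PPh3)2) should give (E)-2-(tributylstannyl)vinylboronic acid MIDA ester F1, and Stille coupling of 28 with F1 should give the trienyl MIDA boronate alcohol F2. Acylation of F2 with mixed anhydride 29 (made from acid 23 as in step 20) should give the boronate/iodide bis-PMB seco ester F3, and DDQ as in step 21 should give the boronate/iodide diol seco ester F4, the MIDA boronate being inert to that oxidant. Slow release of the boronic acid with aqueous K3PO4 in the presence of Pd(OAc)2 and SPhos in THF at high dilution should then form C19–C20 and come back to the route at 34.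

Step 13. What may go wrong: insufficient facial selectivity at C13, because the Felkin preference of the α-methyl aldehyde opposes the 1,5-anti induction, together with epimerization of the aldehyde at C14. Fallback: control from the aldehyde instead of the enolate. It sets out from methyl ketone 10. Kinetic silylation (LiN(SiMe3)2, Me3SiCl, Et3N, THF, −78 °C; the imide α-hydrogen is shielded by allylic strain) should give the trimethylsilyl enol ether F5. A Mukaiyama aldol of F5 with 18 promoted by Me2AlCl (2.5 equiv, CH2Cl2, −78 °C) should proceed through an aluminium chelate spanning the aldehyde oxygen and the C15 silyloxy oxygen. Attack anti to the C14 methyl on that chelate gives the 13,14-anti, 13,15-anti adduct, and the route is rejoined at 20.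

Step 23. What may go wrong: slow cleavage of the hindered silyl ethers, so that long exposure lets the allylic C15 position ionise next to the pentaene or the polyene isomerise. Fallback: desilylation before the polyene exists. It sets out from 31. HF·pyridine/pyridine in THF should give the hexaol bis(dienyl iodide) seco ester F6, in which only dienes are present. Stitching of F6 with 32 under the conditions of step 22, through the unprotected mono-coupled trienylstannane F7, should give 35 directly, since free hydroxyls are spectators in Stille coupling.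

Further compounds
F1 | step 22 | (E)-2-(tributylstannyl)vinylboronic acid MIDA ester | CCCC[Sn](CCCC)(CCCC)/C=C/[B-]12OC(=O)C[N+]1(C)CC(=O)O2
F2 | step 22 | trienyl MIDA boronate alcohol, (2R,3R,4E,6E,8E)-3-methyl-9-(MIDA-boryl)nona-4,6,8-trien-2-ol | C[N+]12CC(=O)O[B-]1(OC(=O)C2)/C=C/C=C/C=C/[C@@H](C)[C@@H](C)O
F3 | step 22 | boronate/iodide bis-PMB seco ester (ester of acid 23 with F2) | C[N+]12CC(=O)O[B-]1(OC(=O)C2)/C=C/C=C/C=C/[C@@H](C)[C@@H](C)OC(=O)[C@@H](C)[C@H](O[Si](C)(C)C(C)(C)C)C[C@@H](OCc1ccc(OC)cc1)CCC[C@H](OCc1ccc(OC)cc1)C[C@H](O[Si](C)(C)C(C)(C)C)C[C@@H](O[Si](C)(C)C(C)(C)C)[C@@H](C)[C@H](O[Si](C)(C)C(C)(C)C)/C=C/C=C/I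
F4 | step 22 | boronate/iodide diol seco ester (F3 without the PMB groups) | C[N+]12CC(=O)O[B-]1(OC(=O)C2)/C=C/C=C/C=C/[C@@H](C)[C@@H](C)OC(=O)[C@@H](C)[C@H](O[Si](C)(C)C(C)(C)C)C[C@@H](O)CCC[C@H](O)C[C@H](O[Si](C)(C)C(C)(C)C)C[C@@H](O[Si](C)(C)C(C)(C)C)[C@@H](C)[C@H](O[Si](C)(C)C(C)(C)C)/C=C/C=C/I
F5 | step 13 | trimethylsilyl enol ether of methyl ketone 10 | O=C1OC[C@H](Cc2ccccc2)N1C(=O)[C@@H](C)[C@H](O[Si](C)(C)C(C)(C)C)C[C@@H](OCc1ccc(OC)cc1)CCC[C@H](OCc1ccc(OC)cc1)CC(=C)O[Si](C)(C)C
F6 | step 23 | hexaol bis(dienyl iodide) seco ester | I/C=C/C=C/[C@@H](C)[C@@H](C)OC(=O)[C@@H](C)[C@H](O)C[C@@H](O)CCC[C@H](O)C[C@H](O)C[C@@H](O)[C@@H](C)[C@H](O)/C=C/C=C/I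
F7 | step 23 | unprotected mono-coupled trienylstannane (C19 coupled, C22 iodide intact) | I/C=C/C=C/[C@@H](C)[C@@H](C)OC(=O)[C@@H](C)[C@H](O)C[C@@H](O)CCC[C@H](O)C[C@H](O)C[C@@H](O)[C@@H](C)[C@H](O)/C=C/C=C/C=C/[Sn](CCCC)(CCCC)CCCC
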